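**Strategy.** The route rests on disconnecting C4–C5 and C6–C7 of the benzenoid ring, so that C5 and C6, the two adjacent bromine-bearing carbons, come from the two carbons of a disilyl alkyne. In one operation, a [4+2] cycloaddition onto a pyrrole-fused 2-pyranone followed by loss of CO2 builds the six-membered carbocycle on a preformed pyrrole ring and puts silicon on C5 and C6. Each silicon is later exchanged for bromine at its own carbon, while C2 and C3 are brominated by ordinary indole chemistry. The precursor is an N-tosylpyrrole fused across C2–C3 to a 2-pyranone (lactone oxygen on the C2 side), a stable pyrrole-2,3-quinodimethane equivalent.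

Key step: step 6

Remark: the pyranone is numbered as the fused system N1, C2, C3, C3a, C4, C5(=O), O6, C7, C7a, so its C4 and C7 become C4 and C7 of the indole. Compounds 4 and 6 (one stereocentre each) and 12 (two bridgeheads, relative configuration fixed by the bridge) are racemic and transient.

Step 1
Reactants: 1 1-tosylpyrrole; 2 ethyl chlorooxoacetate
Product: 3 ethyl 2-oxo-2-(1-tosyl-1H-pyrrol-3-yl)acetate
Conditions: AlCl3 (2.2 equiv), CH2Cl2, 0 °C → rt; ice/HCl quench
Reagents that add atoms: none
Why: Friedel–Crafts acylation, in which AlCl3 directs the N-sulfonylpyrrole to react at C3 rather than C2 (the established site preference of 1-arylsulfonylpyrroles under a strong Lewis acid) and the acyl chloride end of 2 is far more electrophilic than its ester end.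

Step 2
Reactants: 3 ethyl 2-oxo-2-(1-tosyl-1H-pyrrol-3-yl)acetate
Product: 5 ethyl 2-(1-tosyl-1H-pyrrol-3-yl)acetate, via ethyl 2-hydroxy-2-(1-tosyl-1H-pyrrol-3-yl)acetate 4 (not isolated)
Conditions: Et3SiH (3 equiv), CF3CO2H, rt
Reagents that add atoms: none
Why: Ionic hydrogenation of an aryl ketone: hydride transfer to the protonated ketone gives carbinol 4, which ionises to a cation stabilised by the pyrrole ring and takes a second hydride, while the ester and the sulfonamide are inert to silane/acid.

Step 3
Reactants: 5 ethyl 2-(1-tosyl-1H-pyrrol-3-yl)acetate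
Product: 7 ethyl 2-(2-formyl-1-tosyl-1H-pyrrol-3-yl)acetate, via α-chloro methyl ether 6 (not isolated)
Conditions: Cl2CHOMe (1.5 equiv), AlCl3 (2.5 equiv), CH2Cl2, −20 → 0 °C; then ice/H2O
Reagents that add atoms: dichloromethyl methyl ether, COC(Cl)Cl; water, O
Why: Rieche formylation, in which the small chloro(methoxy)carbenium electrophile should attack C2, the pyrrole α-carbon that is also activated by the adjacent C3 alkyl group (α-attack being the expected outcome for N-sulfonylpyrroles with this reagent), and the α-chloro ether 6 is hydrolysed to the aldehyde on aqueous work-up.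

Step 4
Reactants: 7 ethyl 2-(2-formyl-1-tosyl-1H-pyrrol-3-yl)acetate
Product: 8 2-(2-formyl-1-tosyl-1H-pyrrol-3-yl)acetic acid
Conditions: 2 M aq. HCl, 1,4-dioxane, 80 °C
Reagents that add atoms: water, O
Why: Acid-catalysed ester hydrolysis, chosen over saponification because hydroxide would cleave the sulfonyl group from the nitrogen of a 2-formylpyrrole, whereas the sulfonamide and the aldehyde tolerate hot dilute acid.

Step 5
Reactants: 8 2-(2-formyl-1-tosyl-1H-pyrrol-3-yl)acetic acid
Product: 10 1-tosylpyrano[3,4-b]pyrrol-5(1H)-one, via mixed acetic anhydride 9 (not isolated)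
Conditions: Ac2O, 100 °C, short heating; evaporate, crystallise
Reagents that add atoms: none
Why: Cyclodehydration of an ortho-formyl heteroarylacetic acid, the standard entry to fused 2-pyranones: the mixed anhydride 9 acylates the formyl oxygen intramolecularly, and loss of the C4 proton with acetic acid should give the conjugated lactone.

Step 6
Reactants: 10 1-tosylpyrano[3,4-b]pyrrol-5(1H)-one; 11 bis(trimethylsilyl)acetylene
Product: 13 1-tosyl-5,6-bis(trimethylsilyl)-1H-indole, via CO2-bridged cycloadduct 12 (not isolated)
Conditions: 11 (10 equiv), PhBr, sealed tube, 150–160 °C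
Reagents that add atoms: none
Why: The fused 2-pyranone of 10 is a cyclic diene locked s-cis (C4=C3a–C7a=C7) and should add alkyne 11 in a thermal suprafacial [4+2] cycloaddition across C4 and C7 to give the CO2-bridged bicyclo[2.2.2]octadiene 12, which loses CO2 by retro-[4+2] at the reaction temperature. The closest known reaction type is the Diels–Alder/decarboxylation of 2-pyranones, including pyrrole- and indole-fused ones, with alkynes to give benzenoid rings, and bis(trimethylsilyl)acetylene is an established if sluggish partner for 2-pyranones. The one ring closed, the carbocycle C3a–C4–C5–C6–C7–C7a, is formed by intermolecular [4+2] annulation in which both new ring bonds (C4–C5 and C6–C7) arise in one pericyclic event, the pyrrole ring being present beforehand. No stereocentre survives, because the two bridgehead carbons of 12 are held cis by the bridge and become sp2 when CO2 leaves. No regioselectivity is needed since 11 is symmetric, so the only demand is that cycloaddition outrun thermal degradation of 10; a large excess of 11 and the driving force of forming a benzene and a pyrrole ring from a quinodimethane-like diene should secure this. The N-tosyl group tempers the electron richness of the diene enough for 10 to be isolated and heated.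

Step 7
Reactants: 13 1-tosyl-5,6-bis(trimethylsilyl)-1H-indole
Product: 14 5,6-bis(trimethylsilyl)-1H-indole
Conditions: KOH (5 equiv), MeOH–THF–H2O, reflux
Reagents that add atoms: none
Why: Nucleophilic cleavage of the N–S bond of an N-sulfonylindole (the indolide is a good leaving group), under conditions to which aryl–SiMe3 bonds on an electron-rich arene are stable.

Step 8
Reactants: 14 5,6-bis(trimethylsilyl)-1H-indole
Product: 16 2,3,5,6-tetrabromo-1H-indole, via 2,3-dibromo-5,6-bis(trimethylsilyl)-1H-indole 15 (not isolated)
Conditions: NBS (2.1 equiv), DMF, −20 → 0 °C, dark; then NBS (2.2 equiv), 0 °C → rt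
Reagents that add atoms: N-bromosuccinimide, O=C1CCC(=O)N1Br
Why: Electrophilic aromatic bromination followed by ipso-bromodesilylation: the first two equivalents should brominate C3 and then C2 of the pyrrole ring to give 15, and the further equivalents attack the silicon-bearing C5 and C6, where the β-silicon effect and relief of strain between the vicinal silyl groups direct bromine to exactly the carbons that carried silicon, NBS being used because it releases no HBr that could cause protodesilylation.

**Compound list**

1 | 1-tosylpyrrole [1-(4-methylbenzenesulfonyl)-1H-pyrrole] | Cc1ccc(cc1)S(=O)(=O)n1cccc1 | starting material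
2 | ethyl chlorooxoacetate | CCOC(=O)C(=O)Cl | starting material
3 | ethyl 2-oxo-2-(1-tosyl-1H-pyrrol-3-yl)acetate | CCOC(=O)C(=O)c1ccn(c1)S(=O)(=O)c1ccc(C)cc1 | intermediate
4 | ethyl 2-hydroxy-2-(1-tosyl-1H-pyrrol-3-yl)acetate (racemic) | CCOC(=O)C(O)c1ccn(c1)S(=O)(=O)c1ccc(C)cc1 | intermediate (not isolated)
5 | ethyl 2-(1-tosyl-1H-pyrrol-3-yl)acetate | CCOC(=O)Cc1ccn(c1)S(=O)(=O)c1ccc(C)cc1 | intermediate
6 | ethyl 2-{2-[chloro(methoxy)methyl]-1-tosyl-1H-pyrrol-3-yl}acetate (racemic) | CCOC(=O)Cc1ccn(c1C(Cl)OC)S(=O)(=O)c1ccc(C)cc1 | intermediate (not isolated)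
7 | ethyl 2-(2-formyl-1-tosyl-1H-pyrrol-3-yl)acetate | CCOC(=O)Cc1ccn(c1C=O)S(=O)(=O)c1ccc(C)cc1 | intermediate
8 | 2-(2-formyl-1-tosyl-1H-pyrrol-3-yl)acetic acid | OC(=O)Cc1ccn(c1C=O)S(=O)(=O)c1ccc(C)cc1 | intermediate
9 | acetic 2-(2-formyl-1-tosyl-1H-pyrrol-3-yl)acetic anhydride (mixed anhydride) | CC(=O)OC(=O)Cc1ccn(c1C=O)S(=O)(=O)c1ccc(C)cc1 | intermediate (not isolated)
10 | 1-tosylpyrano[3,4-b]pyrrol-5(1H)-one | Cc1ccc(cc1)S(=O)(=O)N1C=CC2=CC(=O)OC=C12 | intermediate
11 | bis(trimethylsilyl)acetylene | C[Si](C)(C)C#C[Si](C)(C)C | starting material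
12 | CO2-bridged cycloadduct: 1-tosyl-5,6-bis(trimethylsilyl)-4,7-dihydro-1H-indole with C4 and C7 spanned by a –C(=O)–O– bridge (carbonyl carbon on C4, oxygen on C7); racemic, one enantiomer drawn | Cc1ccc(cc1)S(=O)(=O)n1ccc2c1[C@@H]1OC(=O)[C@H]2C([Si](C)(C)C)=C1[Si](C)(C)C | intermediate (not isolated)
13 | 1-tosyl-5,6-bis(trimethylsilyl)-1H-indole | Cc1ccc(cc1)S(=O)(=O)n1ccc2cc([Si](C)(C)C)c([Si](C)(C)C)cc21 | intermediate
14 | 5,6-bis(trimethylsilyl)-1H-indole | C[Si](C)(C)c1cc2cc[nH]c2cc1[Si](C)(C)C | intermediate
15 | 2,3-dibromo-5,6-bis(trimethylsilyl)-1H-indole | C[Si](C)(C)c1cc2[nH]c(Br)c(Br)c2cc1[Si](C)(C)C | intermediate (not isolated)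
16 | 2,3,5,6-tetrabromo-1H-indole | Brc1cc2[nH]c(Br)c(Br)c2cc1Br | target

**Totals.** Total step count: 8. Longest linear sequence: 8 steps (1 to 16).

**Steps most likely to fail**

Step 6. The hindered, non-activated disilyl alkyne may add so slowly that thermal breakdown or self-reaction of the diene wins. The fallback sets out from pyranone 10 and uses the smaller, more polarised (bromoethynyl)trimethylsilane (C[Si](C)(C)C#CBr), which carries one bromine in directly. Cycloaddition should give the two regioisomeric lactone-bridged adducts, the 5-bromo-6-(trimethylsilyl) CO2-bridged cycloadduct F1 and the 6-bromo-5-(trimethylsilyl) CO2-bridged cycloadduct F2. These lose CO2 to give 5-bromo-1-tosyl-6-(trimethylsilyl)-1H-indole F3 and 6-bromo-1-tosyl-5-(trimethylsilyl)-1H-indole F4. The mixture need not be separated, because both isomers converge. KOH in MeOH–THF–H2O removes the tosyl group to give 5-bromo-6-(trimethylsilyl)-1H-indole F5 and 6-bromo-5-(trimethylsilyl)-1H-indole F6. NBS (about 3 equiv) in DMF then brominates C3 and C2 and exchanges the one remaining silicon, coming back to the route at target 16.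

Step 8. Silicon–bromine exchange at the second silylated carbon may stall once the ring is deactivated, or the free indole may be over-oxidised, substituted at C7, or protodesilylated by adventitious acid. The fallback sets out from 13 and does the exchange on the oxidation-resistant N-sulfonylindole with molecular bromine. Br2 (about 3.3 equiv) in CH2Cl2 with NaHCO3 at 0 °C → rt should brominate C3 and replace both silyl groups, giving 3,5,6-tribromo-1-tosyl-1H-indole F7. KOH in MeOH–THF–H2O then gives 3,5,6-tribromo-1H-indole F8, and one equivalent of NBS in DMF at 0 °C brominates the only remaining pyrrole position, C2, coming back to the route at target 16.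

Step 3. The electrophile may attack C5 instead of C2, or the sulfonyl group may be lost under the Lewis acid. The fallback sets out from 5 and formylates the free, electron-rich pyrrole instead. NaOEt in EtOH removes the tosyl group to give ethyl 2-(1H-pyrrol-3-yl)acetate F9. Vilsmeier–Haack reaction (POCl3, DMF, 0 °C → rt) should give mainly the C2 iminium salt, [3-(2-ethoxy-2-oxoethyl)-1H-pyrrol-2-yl]methylidene(dimethyl)ammonium chloride F10, since C2 is the α-position next to the alkyl group. Aqueous NaOAc hydrolyses it to ethyl 2-(2-formyl-1H-pyrrol-3-yl)acetate F11, which is separated from any 5-formyl isomer. TsCl, Et3N and DMAP in CH2Cl2 then re-install the sulfonyl group, coming back to the route at 7.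

**Further compounds**

F1 | step 6 | 5-bromo-6-(trimethylsilyl) CO2-bridged cycloadduct (1-tosyl-4,7-dihydroindole with –C(=O)–O– bridge from C4 to C7; racemic, one enantiomer drawn) | Cc1ccc(cc1)S(=O)(=O)n1ccc2c1[C@@H]1OC(=O)[C@H]2C(Br)=C1[Si](C)(C)C
F2 | step 6 | 6-bromo-5-(trimethylsilyl) CO2-bridged cycloadduct (1-tosyl-4,7-dihydroindole with –C(=O)–O– bridge from C4 to C7; racemic, one enantiomer drawn) | Cc1ccc(cc1)S(=O)(=O)n1ccc2c1[C@@H]1OC(=O)[C@H]2C([Si](C)(C)C)=C1Br
F3 | step 6 | 5-bromo-1-tosyl-6-(trimethylsilyl)-1H-indole | Cc1ccc(cc1)S(=O)(=O)n1ccc2cc(Br)c([Si](C)(C)C)cc21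
F4 | step 6 | 6-bromo-1-tosyl-5-(trimethylsilyl)-1H-indole | Cc1ccc(cc1)S(=O)(=O)n1ccc2cc([Si](C)(C)C)c(Br)cc21
F5 | step 6 | 5-bromo-6-(trimethylsilyl)-1H-indole | C[Si](C)(C)c1cc2[nH]ccc2cc1Br
F6 | step 6 | 6-bromo-5-(trimethylsilyl)-1H-indole | C[Si](C)(C)c1cc2cc[nH]c2cc1Br
F7 | step 8 | 3,5,6-tribromo-1-tosyl-1H-indole | Cc1ccc(cc1)S(=O)(=O)n1cc(Br)c2cc(Br)c(Br)cc21
F8 | step 8 | 3,5,6-tribromo-1H-indole | Brc1c[nH]c2cc(Br)c(Br)cc12
F9 | step 3 | ethyl 2-(1H-pyrrol-3-yl)acetate | CCOC(=O)Cc1cc[nH]c1
F10 | step 3 | [3-(2-ethoxy-2-oxoethyl)-1H-pyrrol-2-yl]methylidene(dimethyl)ammonium chloride | CCOC(=O)Cc1cc[nH]c1C=[N+](C)C.[Cl-]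
F11 | step 3 | ethyl 2-(2-formyl-1H-pyrrol-3-yl)acetate | CCOC(=O)Cc1cc[nH]c1C=O
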